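## Retrosynthetic overview

- Target ⇒ mono-furanoid mono-epoxide: the cis-5,6-diol comes from acid hydration of the last (5R,6S)-oxirane, with water entering at C6 with retention.
- Mono-furanoid mono-epoxide ⇒ C2-symmetric (5R,6S,5'R,6'S)-diepoxide: C8'–O disconnection; one of the two identical vinyl oxiranes is ring-expanded to the 2,5-dihydrofuran (epoxide–furanoxide rearrangement).
- Diepoxide ⇒ β-carotene: both oxiranes are placed directly on the C5=C6 and C5'=C6' bonds of the intact C40 polyene by one catalyst-controlled double epoxidation; no C–C bond is made.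
- Ring order: cyclohexene rings and polyene are bought; two oxirane rings (step 1); dihydrofuran ring (step 2); remaining oxirane opened to the diol (step 3).

Assumption: the SMILES is read as all-E with a cis-(5R,6S)-diol end and a (5'R,8'R)-furanoid end (chain at C8' trans to the C5' methyl); the facial sense of the epoxidation catalyst is predicted by analogy with cis-β-methylstyrene and is to be calibrated on β-ionone.

General handling: argon, dim light, BHT-stabilised solvents, base-washed glassware, chromatography on Et3N-deactivated silica.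

## Route

Step 1
Reactants: 1 (all-E)-β,β-carotene
Product: 3 (5R,6S,5'R,6'S)-5,6:5',6'-diepoxy-5,6,5',6'-tetrahydro-β,β-carotene, via (5R,6S)-5,6-epoxy-5,6-dihydro-β,β-carotene 2 (not isolated)
Conditions: Shi glucose-derived N-(p-tolyl)oxazolidinone ketone (0.6 equiv, enantiomer chosen for the 5R,6S configuration), Oxone (2.6 equiv KHSO5, slow addition), K2CO3 (6 equiv), Bu4NHSO4 (0.1 equiv), DME/DMM/toluene, aq. K2CO3–AcOH buffer pH 8, −10 to 0 °C; then chiral-phase HPLC to remove meso isomer
Reagents that add atoms: potassium peroxymonosulfate KHSO5 (active salt of Oxone), [K+].[O-]S(=O)(=O)OO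
Why: Proposed new method: the chiral dioxirane formed from the ketone and KHSO5 transfers oxygen in a concerted spiro transition state to the twisted, tetrasubstituted C5=C6 and C5'=C6' bonds (the bonds peracids attack first in β-carotene), and with the polyenyl group at C6 placed against the oxazolidinone as the aryl group is in cis-β-methylstyrene the chosen ketone enantiomer should deliver the oxygen to the face that gives 5R,6S at each end, the second epoxidation raising the enantiomeric purity of the C2-symmetric product at the cost of some meso isomer; the closest known reaction type is the Shi asymmetric epoxidation of conjugated cis-alkenes and of tetrasubstituted benzylidenecyclobutanes.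

Step 2
Reactants: 3 (5R,6S,5'R,6'S)-5,6:5',6'-diepoxy-5,6,5',6'-tetrahydro-β,β-carotene
Product: 4 (5R,6S,5'R,8'R)-5,6:5',8'-diepoxy-5,6,5',8'-tetrahydro-β,β-carotene
Conditions: dry HCl (2 mol %, Et2O stock), Et2O/CH2Cl2 4:1, −20 °C; Et3N quench at ca. 50% conversion; chromatography (3 recycled, 8'S epimer and bis-furanoid removed)
Reagents that add atoms: none
Why: Acid-catalysed epoxide–furanoxide rearrangement (vinyl oxirane to 2,5-dihydrofuran ring expansion): protonation and C6'–O heterolysis give a polyenyl cation that the C5' hydroxyl captures at C8', so C5' stays R because its C–O bond never breaks, while C8' forms as both epimers and the 8'R isomer is separated; the reaction is stopped near half conversion because the two ends are equivalent.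

Step 3
Reactants: 4 (5R,6S,5'R,8'R)-5,6:5',8'-diepoxy-5,6,5',8'-tetrahydro-β,β-carotene
Product: 5 (5R,6S,5'R,8'R)-5',8'-epoxy-5,6,5',8'-tetrahydro-β,β-carotene-5,6-diol
Conditions: HClO4 (0.02 M), THF/H2O 2:1, 0 °C, HPLC-monitored; NaHCO3 quench; chromatography then HPLC
Reagents that add atoms: water, O
Why: Acid-catalysed SN1 hydrolysis of the remaining vinyl epoxide: C6–O heterolysis gives the polyenyl cation, which water captures at C6 on the face of the C5 hydroxyl (anti to the C5 methyl, hydrogen-bond guided, as in the syn hydrolysis of 1-arylcyclohexene oxides), giving the cis-(5R,6S)-diol with net retention at C6 while C5, C5' and C8' are untouched and the furanoid end survives the dilute acid.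

## Compound list

1 | (all-E)-β,β-carotene | CC(/C=C/C=C(C)/C=C/C1=C(C)CCCC1(C)C)=C\C=C\C=C(C)\C=C\C=C(/C)\C=C\C1=C(C)CCCC1(C)C | starting material
2 | (5R,6S)-5,6-epoxy-5,6-dihydro-β,β-carotene (one ring carries the 5,6-oxirane) | CC(/C=C/C=C(C)/C=C/[C@@]12O[C@]1(C)CCCC2(C)C)=C\C=C\C=C(C)\C=C\C=C(/C)\C=C\C1=C(C)CCCC1(C)C | intermediate
3 | (5R,6S,5'R,6'S)-5,6:5',6'-diepoxy-5,6,5',6'-tetrahydro-β,β-carotene (C2-symmetric bis-oxirane) | CC(/C=C/C=C(C)/C=C/[C@@]12O[C@]1(C)CCCC2(C)C)=C\C=C\C=C(C)\C=C\C=C(/C)\C=C\[C@@]12O[C@]1(C)CCCC2(C)C | intermediate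
4 | (5R,6S,5'R,8'R)-5,6:5',8'-diepoxy-5,6,5',8'-tetrahydro-β,β-carotene (one 5,6-oxirane end, one 5',8'-dihydrofuran end with the chain at C8' trans to the C5' methyl) | CC(/C=C/C=C(C)/C=C/[C@@]12O[C@]1(C)CCCC2(C)C)=C\C=C\C=C(C)\C=C\C=C(/C)[C@H]1C=C2C(C)(C)CCC[C@@]2(C)O1 | intermediate
5 | (5R,6S,5'R,8'R)-5',8'-epoxy-5,6,5',8'-tetrahydro-β,β-carotene-5,6-diol (cis-5,6-diol end, 5',8'-dihydrofuran end) | CC(/C=C/C=C(C)/C=C/[C@]1(O)C(C)(C)CCC[C@@]1(C)O)=C\C=C\C=C(C)\C=C\C=C(/C)[C@H]1C=C2C(C)(C)CCC[C@@]2(C)O1 | target

## Summary and risks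

Total step count: 3. Longest linear sequence: 3 steps (1 → 3 → 4 → 5).

Steps most likely to fail:

Step 1 (face selectivity on a tetrasubstituted alkene is unproven; over-oxidation of the chain; meso isomer). Fallback: set out from 1 and give up reagent control. Epoxidise with mCPBA (2.2 equiv) over solid NaHCO3 in CH2Cl2 at 0 °C. This gives the statistical 1:2:1 mixture of 3, the meso isomer (5R,6S,5'S,6'R)-5,6:5',6'-diepoxy-5,6,5',6'-tetrahydro-β,β-carotene F1 and the enantiomer (5S,6R,5'S,6'R)-5,6:5',6'-diepoxy-5,6,5',6'-tetrahydro-β,β-carotene F2. Resolve the three by preparative HPLC on a cellulose tris(3,5-dimethylphenylcarbamate) phase, assign by CD, and come back to the route at 3.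

Step 3 (the cation may close to the bis-furanoid instead of taking up water, or water may enter anti to give the 6R trans-diol). Fallback: set out from 4 and open the oxirane with metal-controlled double inversion instead of a free cation. Pd(PPh3)4 (5 mol %) under CO2 (1 atm) in THF ionises the vinyl oxirane anti to a π-allyl palladium alkoxide, which takes up CO2 and closes anti to the metal. The product is the cis-fused cyclic carbonate (5R,6S,5'R,8'R)-5',8'-epoxy-5,6,5',8'-tetrahydro-β,β-carotene-5,6-diyl carbonate F4, with net retention at C6. LiOH in THF/MeOH/H2O then gives the diol, coming back to the route at 5.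

Step 2 (statistical mono/bis rearrangement and roughly equal C8' epimers limit the yield per pass). Fallback: set out from 1 and break the symmetry at the oxidation stage. Run the step 1 catalyst system with only 0.7 equiv KHSO5 so that 2 is the main product and is isolated, with 1 recycled. Rearrange 2 to completion with dry HCl in Et2O to give (5R,8R)-5,8-epoxy-5,8-dihydro-β,β-carotene F3 after removal of its 8S epimer. Epoxidise the remaining β end of F3 with the same chiral ketone and KHSO5; the dihydrofuran C=C, flanked by two allylic C–O bonds, is less nucleophilic than the tetrasubstituted ring alkene. With the locants of the two ends exchanged, the product is 4, where the fallback comes back to the route.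

## Further compounds

F1 | step 1 | (5R,6S,5'S,6'R)-5,6:5',6'-diepoxy-5,6,5',6'-tetrahydro-β,β-carotene (meso) | CC(/C=C/C=C(C)/C=C/[C@@]12O[C@]1(C)CCCC2(C)C)=C\C=C\C=C(C)\C=C\C=C(/C)\C=C\[C@]12O[C@@]1(C)CCCC2(C)C
F2 | step 1 | (5S,6R,5'S,6'R)-5,6:5',6'-diepoxy-5,6,5',6'-tetrahydro-β,β-carotene | CC(/C=C/C=C(C)/C=C/[C@]12O[C@@]1(C)CCCC2(C)C)=C\C=C\C=C(C)\C=C\C=C(/C)\C=C\[C@]12O[C@@]1(C)CCCC2(C)C
F3 | step 2 | (5R,8R)-5,8-epoxy-5,8-dihydro-β,β-carotene | CC(/C=C/C=C(C)/C=C/C1=C(C)CCCC1(C)C)=C\C=C\C=C(C)\C=C\C=C(/C)[C@H]1C=C2C(C)(C)CCC[C@@]2(C)O1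
F4 | step 3 | (5R,6S,5'R,8'R)-5',8'-epoxy-5,6,5',8'-tetrahydro-β,β-carotene-5,6-diyl carbonate (cis-fused cyclic carbonate) | CC(/C=C/C=C(C)/C=C/[C@@]12OC(=O)O[C@]1(C)CCCC2(C)C)=C\C=C\C=C(C)\C=C\C=C(/C)[C@H]1C=C2C(C)(C)CCC[C@@]2(C)O1
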